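The trap in this flask is to take the dissolving and the round of the second catalyst for a drain on the catalyst, and then to look for a share that slides with conversion.

solid substrate 10 mM; coupling partner 10.0 mM; free catalyst 1.0 mM; second catalyst 16 µM

    solid substrate ⇌ starting material, rate k1*(cs1 - [starting material]) while solid is left; crystals form when [starting material] > cs1 (cs1 = 4.4 mM, k1 = 0.050 h⁻¹)
    starting material + free catalyst → free catalyst + open intermediate (k2 = 81 M⁻¹ h⁻¹)
    coupling partner + catalyst intermediate → second catalyst + product (k3 = 1900 M⁻¹ h⁻¹)
    second catalyst + open intermediate ⇌ catalyst intermediate (K4 = 9400 M⁻¹, k4 = 5.6 × 10⁵ M⁻¹ h⁻¹)
    2 free catalyst ⇌ resting dimer, settled at all times (K5 = 700 M⁻¹)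

- two of one species on the left: rate k times its square, two consumed each time
- as a solid, counted per litre of solution: solid substrate
- at the start none of the solid substrate is in solution
- what has only dissolved of solid substrate counts as not reacted
- a form made of two catalysts counts as two
- "the catalyst" is free catalyst with its forms; second catalyst is a second catalyst
- charge of solid substrate (flask): 10 mM

- the form that holds most of the catalyst when 20% of the solid substrate are converted (what has only dissolved counts as not reacted) (resting dimer / free catalyst)
- its share of the catalyst then

The step that takes the starting material hands back the free catalyst it uses, and the catalyst intermediate is a form of the second catalyst. So I count two forms of the catalyst: c(free catalyst) plus two times c(resting dimer) equals 1.0 mM, while c(resting dimer) is 700 M⁻¹ times c(free catalyst) squared. Solving this, I get c(free catalyst) = 0.560 mM, which is 56.0% of the charge. I carry this free share, the fraction of the catalyst charged that stands as free catalyst at dimer balance. Free catalyst therefore holds more than the resting dimer. With c(free catalyst) held, the step that takes the starting material is pseudo-first-order, with constant 0.0454 h⁻¹.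

Now the neighbouring flask, the same but with twice the coupling partner. The coupling partner stands neither in the balance nor in that step. So I reckon that both flasks hold the same free share and reach 20% conversion at the same time.

The forecast names free catalyst at 56%, on the ground that “the split doesn't depend on conversion or on the dissolution kinetics”. It stands on the same balance as my reckoning.

The flask gives free catalyst at 56.0%, after 28.9 h. With twice the coupling partner, the time to that conversion changes by a factor of 1.00 and the rate by a factor of 1.02. I use the free share once more. Taking product as made at the pace the starting material reacts, the rate of 0.0956 mM h⁻¹ at 28.9 h, divided by the rate constant of that step and by the free share of 1.0 mM, asks for c(starting material) = 2.11 mM. The flask held 1.96 mM after 20.0 h and 2.26 mM after 40.0 h.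

The numbers of this flask stand for no real mixture; the result is computed.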